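Compound numbers refer to the list after the steps.

## Analysis of the target

Target 21 is an isoflavanone. Ring A (C4a–C8a, with 5-OH, 6-OMe and 7-OH) is fused to the dihydropyranone ring C (O1, C2, C3, C4), and ring B, a 3-hydroxy-4,5-dimethoxyphenyl group, stands on C3. C3 is the only stereocentre; it is R, benzylic to ring B and α to the C4 carbonyl, and there is no second stereocentre from which it could be relayed. This position is the sensitive one: base or strong acid enolises the α-aryl ketone and racemises C3, and oxidants can dehydrogenate C2–C3 to the flat isoflavone. The three free phenols are oxidation-prone and must be told apart from the three methyl ethers, so the phenols are carried as benzyl ethers and the methyl ethers come in with the building blocks. The difficulty is therefore to create C3 as a single enantiomer and to keep it through the construction of the ketone. The strategy rests on ring C: O1, C8a, C4a and C4 form a 1-oxadiene when ring A is drawn as its ortho-quinone methide with C4 as a methylene, and C2–C3, with ring B on C3 and an alkoxy group on C2, is a β-aryl enol ether. A [4+2] cycloaddition of the two makes ring C and C3 together, at a stage where C3 is not yet next to a carbonyl; the price is that the C4 oxygen has to be introduced afterwards.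

## Retrosynthetic reasoning

**21 to 20.** The three phenolic O–H bonds are traced back to O-benzyl ethers. Benzyl is chosen because it can be removed at the very end by neutral hydrogenolysis, the only kind of deprotection that leaves the enolisable C3 of the ketone alone, and because it survives every earlier step.

**20 to 18.** The C4 carbonyl is traced back to the C4 methylene of isoflavan 18. This is the concession the ring-forming step demands: a quinone methide supplies C4 as CH2. In the forward sense C4 is the one C–H position whose cation is stabilised by three oxygen donors of ring A (O1 and the 5- and 7-benzyloxy groups), so a hydride-abstracting quinone in the presence of water should oxidise it selectively, through carbinol 19. The step must not let the C4 cation lose the C3 proton.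

**18 to 17.** An alkoxy group is put back on C2, which makes C2 an acetal carbon. This returns ring C to the oxidation level of a cycloadduct and gives the auxiliary a place to sit. Forward, the exocyclic C2–O bond is ionised and the oxocarbenium ion is reduced by a silane; the auxiliary alcohol 13 is released for reuse.

**17 to 9 and 14.** The key disconnection cuts C3–C4 and O1–C2 in a retro-[4+2] sense. It gives ortho-quinone methide 16, which is too reactive to store and is released in the flask from Boc-oxybenzyl alcohol 9, and the (E)-enol ether 14 of (1R,2S)-2-phenylcyclohexanol. Cutting here, and not at C2–C3 or C4–C4a, forms both ring bonds and the stereocentre in one step from two fragments of similar size. It also lets the polarity of the enol ether decide that ring B ends on C3. Forward, the cycloaddition has to be faster than self-condensation of 16 and has to take place on one face of 14.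

**14 to 12 and 13, and back to 10.** The vinyl C–O bond of 14 is cut to (E)-vinyl iodide 12 and alcohol 13. A copper-catalysed coupling forms this bond with retention of the alkene geometry, which an olefination with an alkoxymethyl ylide would not control. Iodide 12 comes from aldehyde 11 by a one-carbon iodo-olefination, and 11 from commercial phenol 10 by benzylation.

**9 to 6.** The hydroxymethyl carbon and the carbonate of 9 are removed in turn: 9 from aldehyde 8 by reduction, 8 from salicylaldehyde 7 by acylation of the phenol, 7 from phenol 6 by ortho-formylation. Phenol 6 is symmetric and its only free ring positions are the two equivalent ones ortho to the hydroxyl group, so the formylation has no regiochemical choice.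

**6 to 1.** The phenolic oxygen of 6 is traced to the carboxyl carbon of gallate 1 by an aryl migration from carbon to oxygen. The ester is benzylated (2), reduced to alcohol 3, oxidised to aldehyde 4 and converted by peracid oxidation through formate 5 into 6. The longer path from 1 is accepted because 1 already carries the 4-methoxy group between two free phenols, which is the oxygen pattern of ring A.

## Alternatives that were turned down

**Alternative 1:** Ring A is built last, by cutting C4a–C5. The precursor is the pyranone keto ester A1, a polyketide chain masked as a 5-aryl-4-pyranone. Forward, Mg(OMe)2 or LiN(SiMe3)2 deprotonates the side chain, the vinylogous carbon of the pyranone (the later C4a) attacks the methyl ester, and loss of methanol with enolisation gives isoflavone A2.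
- For: the route is biomimetic, it places 5-OH, 6-OMe and 7-OH without protecting groups on ring A, and C4 is a carbonyl from the start, so no benzylic oxidation is needed. On redox economy it is stronger than the chosen route.
- Against: A2 is achiral. C3 would arise only in a later enantioselective reduction of C2=C3, which delivers the enolisable ketone directly under reducing conditions and invites over-reduction at C4 and racemisation. A1 has three acidic sites and an α-methoxy β-keto ester, so both its assembly and the site of its enolisation are open questions.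
- Comparison: the chosen strategy offers a stereocentre formed in the ring-forming step under auxiliary control, as diastereomers that can be separated, at a carbon that cannot enolise when it is made.

**Alternative 2:** Ring C is closed by cutting C2–C3. Forward, Rh2(S-PTTL)4 or its enantiomer decomposes diazoketone A3, and the carbenoid at C3 inserts into a C–H bond of the ortho methoxy group to give chromanone A4.
- For: it is the shortest plan. The stereocentre and the ketone arise together, catalytically and under neutral conditions, with no auxiliary and no late oxidation. On step and redox economy it is clearly stronger.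
- Against: insertion into a methyl C–H bond through a six-membered transition state must compete with attack of the carbenoid on the ether oxygen (oxonium ylide and [1,2]-shift) and with addition to the electron-rich rings A and B. Enantiocontrol for this ring size is not established. A3 needs a 2,6-disubstituted deoxybenzoin with differentiated ortho oxygens and a diazo transfer at a hindered ketone. A4 is already the labile ketone when the silyl ether still has to be removed.
- Comparison: the chosen strategy is longer but rests on a cycloaddition whose regiochemistry follows from polarity, and it does not depend on the chemoselectivity of a carbenoid among several reactive sites.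

**Alternative 3:** C4a–C4 and O1–C2 are cut. Forward, PhB(OH)2 and acetic acid condense phenol 6 with arylacrolein A5 at the ortho carbon, and the vinyl ortho-quinone methide closes by oxa-6π electrocyclisation to isoflavene A6.
- For: it is highly convergent and uses the same phenol 6. The C3=C4 bond of A6 could take up the C4 oxygen and the C3 hydrogen together by hydroboration and oxidation, with no cation next to C3–H. On this point it is stronger than the chosen route.
- Against: A6 is achiral, so C3 depends on reagent- or catalyst-controlled addition to a trisubstituted 1,2-diaryl alkene flanked by the 5-benzyloxy group, and the enantiomers cannot be separated as diastereomers. The borate-templated condensation is at home with β,β-disubstituted enals, whereas A5 is a polymerisation-prone acceptor that can also react at its β-carbon.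
- Comparison: the chosen strategy gives up two or three steps and accepts a late oxidation. In return C3 is fixed by a covalently bound, recoverable auxiliary in a bond-forming step with a clear facial model.

Key step: step 11

Assumption: the sense of facial induction by the (1R,2S) auxiliary follows the conformational model given under step 11; should the cycloaddition favour the other face, the equally available (1S,2R) alcohol would be carried through the same steps.

## Route

Step 1
Reactants: 1 methyl 3,5-dihydroxy-4-methoxybenzoate
Product: 2 methyl 3,5-bis(benzyloxy)-4-methoxybenzoate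
Conditions: BnBr (2.3 equiv), K2CO3, DMF, 60 °C
Reagents that add atoms: benzyl bromide, BrCc1ccccc1
Why: Williamson etherification of both phenols; the ester and the flanked methyl ether are inert to K2CO3 in DMF.

Step 2
Reactants: 2 methyl 3,5-bis(benzyloxy)-4-methoxybenzoate
Product: 3 [3,5-bis(benzyloxy)-4-methoxyphenyl]methanol
Conditions: LiAlH4, THF, 0 °C
Reagents that add atoms: none
Why: Hydride reduction of the benzoate to the primary alcohol; aryl benzyl and methyl ethers do not react.

Step 3
Reactants: 3 [3,5-bis(benzyloxy)-4-methoxyphenyl]methanol
Product: 4 3,5-bis(benzyloxy)-4-methoxybenzaldehyde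
Conditions: MnO2 (activated, excess), CH2Cl2, rt
Reagents that add atoms: none
Why: MnO2 oxidises benzylic alcohols to aldehydes and stops there.

Step 4
Reactants: 4 3,5-bis(benzyloxy)-4-methoxybenzaldehyde
Product: 6 3,5-bis(benzyloxy)-4-methoxyphenol, via aryl formate 5 (not isolated)
Conditions: mCPBA, CH2Cl2, 0 °C to rt; aq. NaHCO3 wash; then K2CO3 (cat.), MeOH, rt, under N2
Reagents that add atoms: mCPBA, O=C(OO)c1cccc(Cl)c1
Why: Baeyer–Villiger (Dakin-type) oxidation; the electron-rich trialkoxyaryl group migrates in preference to hydrogen to give formate 5, which is cleaved by methanolysis, as is standard for 3,4,5-trialkoxybenzaldehydes.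

Step 5
Reactants: 6 3,5-bis(benzyloxy)-4-methoxyphenol
Product: 7 2,4-bis(benzyloxy)-6-hydroxy-3-methoxybenzaldehyde
Conditions: MgCl2, Et3N, (CH2O)n, THF, reflux
Reagents that add atoms: paraformaldehyde (as formaldehyde), C=O
Why: Magnesium-mediated ortho-formylation (Casnati–Skattebøl): the magnesium phenoxide delivers formaldehyde to the ortho carbon and a second formaldehyde oxidises the salicyl alcohol to the aldehyde. The two free ring positions are equivalent and both ortho to the hydroxyl group, so a single monoaldehyde is expected.

Step 6
Reactants: 7 2,4-bis(benzyloxy)-6-hydroxy-3-methoxybenzaldehyde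
Product: 8 tert-butyl 3,5-bis(benzyloxy)-2-formyl-4-methoxyphenyl carbonate
Conditions: Boc2O, i-Pr2NEt, DMAP (cat.), CH2Cl2, 0 °C to rt
Reagents that add atoms: di-tert-butyl dicarbonate, CC(C)(C)OC(=O)OC(=O)OC(C)(C)C
Why: DMAP-catalysed acylation of the phenol gives the aryl tert-butyl carbonate.

Step 7
Reactants: 8 tert-butyl 3,5-bis(benzyloxy)-2-formyl-4-methoxyphenyl carbonate
Product: 9 tert-butyl 3,5-bis(benzyloxy)-2-(hydroxymethyl)-4-methoxyphenyl carbonate
Conditions: BH3·THF, THF, 0 °C; then MeOH, pH 7 buffer
Reagents that add atoms: none
Why: Borane reduces the aldehyde through a neutral alkoxyborane, so no free alkoxide arises that could attack the carbonate. A borohydride salt is avoided because the alkoxide it forms is the very trigger for Boc transfer and quinone methide release, which would end in over-reduction to the methylphenol.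

Step 8
Reactants: 10 3-hydroxy-4,5-dimethoxybenzaldehyde
Product: 11 3-(benzyloxy)-4,5-dimethoxybenzaldehyde
Conditions: BnBr, K2CO3, DMF, rt
Reagents that add atoms: benzyl bromide, BrCc1ccccc1
Why: Williamson etherification of the single phenol.

Step 9
Reactants: 11 3-(benzyloxy)-4,5-dimethoxybenzaldehyde
Product: 12 1-(benzyloxy)-5-[(E)-2-iodovinyl]-2,3-dimethoxybenzene
Conditions: CrCl2 (6 equiv), CHI3 (2 equiv), THF, 0 °C to rt, dark
Reagents that add atoms: iodoform, IC(I)I
Why: Takai olefination; the geminal dichromium species adds to the aldehyde and eliminates from the less crowded arrangement, which for aryl aldehydes gives the (E)-vinyl iodide with high selectivity.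

Step 10
Reactants: 12 1-(benzyloxy)-5-[(E)-2-iodovinyl]-2,3-dimethoxybenzene (1.2 equiv); 13 (1R,2S)-2-phenylcyclohexanol
Product: 14 1-(benzyloxy)-2,3-dimethoxy-5-[(E)-2-{[(1R,2S)-2-phenylcyclohexyl]oxy}vinyl]benzene
Conditions: CuI (10 mol%), 3,4,7,8-tetramethyl-1,10-phenanthroline (20 mol%), Cs2CO3, toluene, 80 °C; chromatography on Et3N-deactivated silica
Reagents that add atoms: none
Why: Copper-catalysed Ullmann-type C–O coupling of a vinyl iodide with an aliphatic alcohol; oxidative addition to monovalent copper and reductive elimination retain the alkene geometry, and the carbinol stereocentres of 13 are not touched.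

Step 11
Reactants: 9 tert-butyl 3,5-bis(benzyloxy)-2-(hydroxymethyl)-4-methoxyphenyl carbonate; 14 1-(benzyloxy)-2,3-dimethoxy-5-[(E)-2-{[(1R,2S)-2-phenylcyclohexyl]oxy}vinyl]benzene (2 equiv, excess recovered)
Product: 17 (2S,3R)-5,7-bis(benzyloxy)-3-[3-(benzyloxy)-4,5-dimethoxyphenyl]-6-methoxy-2-{[(1R,2S)-2-phenylcyclohexyl]oxy}chroman, via Boc-shifted magnesium phenolate 15 (not isolated), via ortho-quinone methide 16 (not isolated)
Conditions: t-BuMgCl (1.05 equiv relative to 9), toluene, −78 °C, slow warming to rt
Reagents that add atoms: none
Why: t-BuMgCl deprotonates the benzylic alcohol of 9, the magnesium alkoxide takes over the Boc group through a six-membered transition state (15), and the phenolate expels the benzylic carbonate (which loses CO2) to release ortho-quinone methide 16 below 0 °C. 16 then reacts as an electron-poor 1-oxadiene (O1=C8a–C4a=C4) with the electron-rich enol ether 14 in an inverse-electron-demand hetero-Diels–Alder reaction, the known behaviour of quinone methides released in this way towards enol ethers, including those of trans-2-phenylcyclohexanol. Ring C is closed by this intermolecular [4+2] cycloaddition, which forms C3–C4 and O1–C2 in one asynchronous step and restores the aromaticity of ring A. Regiochemistry follows the polarity of the partners: the nucleophilic, aryl-bearing carbon of 14 bonds to the methide carbon C4 and O1 bonds to the oxygen-bearing carbon, so ring B ends on C3 and the alkoxy group on C2. C3 is controlled by the auxiliary: in the s-trans enol ether conformer with the carbinol C–H in the enol ether plane, the phenyl group covers the face that is Si at the aryl-bearing carbon, so 16 should add to the Re face, which gives 3R. C2 follows from suprafacial addition to the (E)-alkene and is trans to ring B (2S); because C4 is a methylene, endo and exo approach give the same product. The step needs facial selectivity, secured by the auxiliary with the minor diastereomer removable by chromatography, and it needs capture of 16 to outrun its self-condensation, for which the excess of 14 and the slow warming are meant.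

Step 12
Reactants: 17 (2S,3R)-5,7-bis(benzyloxy)-3-[3-(benzyloxy)-4,5-dimethoxyphenyl]-6-methoxy-2-{[(1R,2S)-2-phenylcyclohexyl]oxy}chroman
Product: 18 (3R)-5,7-bis(benzyloxy)-3-[3-(benzyloxy)-4,5-dimethoxyphenyl]-6-methoxychroman
Conditions: Et3SiH (5 equiv), BF3·OEt2 (1.5 equiv), CH2Cl2, −78 to −40 °C; aq. NaHCO3
Reagents that add atoms: none
Why: Ionic hydrogenation of the acetal: BF3 ionises the exocyclic C2–O bond and Et3SiH reduces the ring oxocarbenium ion, with low temperature and excess silane chosen so that hydride capture is faster than loss of the C3 proton. C3 itself is not a reacting centre, and alcohol 13 is recovered.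

Step 13
Reactants: 18 (3R)-5,7-bis(benzyloxy)-3-[3-(benzyloxy)-4,5-dimethoxyphenyl]-6-methoxychroman
Product: 20 (3R)-5,7-bis(benzyloxy)-3-[3-(benzyloxy)-4,5-dimethoxyphenyl]-6-methoxychroman-4-one, via isoflavan-4-ol 19 (not isolated)
Conditions: DDQ (2.5 equiv), CH2Cl2/aq. NaH2PO4–Na2HPO4 buffer pH 7 (10:1), 0 °C to rt
Reagents that add atoms: water, O
Why: DDQ benzylic oxidation: hydride is abstracted from C4, the only C–H whose cation is stabilised by O1 and the 5- and 7-benzyloxy groups; water captures the cation to give carbinol 19, and a second hydride abstraction gives the aryl ketone, as known for C4 of 5,7-dialkoxyflavans. The buffered two-phase medium is meant to make capture by water faster than loss of the C3 proton and to keep 19 from re-ionising.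

Step 14
Reactants: 20 (3R)-5,7-bis(benzyloxy)-3-[3-(benzyloxy)-4,5-dimethoxyphenyl]-6-methoxychroman-4-one
Product: 21 (3R)-5,7-dihydroxy-3-(3-hydroxy-4,5-dimethoxyphenyl)-6-methoxychroman-4-one
Conditions: H2 (1 atm), 10% Pd/C, EtOAc, rt
Reagents that add atoms: none
Why: Hydrogenolysis of the three aryl benzyl ethers under neutral conditions; the electron-rich aryl ketone is not expected to be reduced, and no acid or base is present to enolise C3.

## Compound list

1 | methyl 3,5-dihydroxy-4-methoxybenzoate | COC(=O)c1cc(O)c(OC)c(O)c1 | starting material
2 | methyl 3,5-bis(benzyloxy)-4-methoxybenzoate | COC(=O)c1cc(OCc2ccccc2)c(OC)c(OCc2ccccc2)c1 | intermediate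
3 | [3,5-bis(benzyloxy)-4-methoxyphenyl]methanol | OCc1cc(OCc2ccccc2)c(OC)c(OCc2ccccc2)c1 | intermediate
4 | 3,5-bis(benzyloxy)-4-methoxybenzaldehyde | O=Cc1cc(OCc2ccccc2)c(OC)c(OCc2ccccc2)c1 | intermediate
5 | 3,5-bis(benzyloxy)-4-methoxyphenyl formate | O=COc1cc(OCc2ccccc2)c(OC)c(OCc2ccccc2)c1 | intermediate (not isolated)
6 | 3,5-bis(benzyloxy)-4-methoxyphenol | Oc1cc(OCc2ccccc2)c(OC)c(OCc2ccccc2)c1 | intermediate
7 | 2,4-bis(benzyloxy)-6-hydroxy-3-methoxybenzaldehyde | O=Cc1c(O)cc(OCc2ccccc2)c(OC)c1OCc1ccccc1 | intermediate
8 | tert-butyl 3,5-bis(benzyloxy)-2-formyl-4-methoxyphenyl carbonate | O=Cc1c(OC(=O)OC(C)(C)C)cc(OCc2ccccc2)c(OC)c1OCc1ccccc1 | intermediate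
9 | tert-butyl 3,5-bis(benzyloxy)-2-(hydroxymethyl)-4-methoxyphenyl carbonate | OCc1c(OC(=O)OC(C)(C)C)cc(OCc2ccccc2)c(OC)c1OCc1ccccc1 | intermediate
10 | 3-hydroxy-4,5-dimethoxybenzaldehyde | COc1cc(C=O)cc(O)c1OC | starting material
11 | 3-(benzyloxy)-4,5-dimethoxybenzaldehyde | COc1cc(C=O)cc(OCc2ccccc2)c1OC | intermediate
12 | 1-(benzyloxy)-5-[(E)-2-iodovinyl]-2,3-dimethoxybenzene | COc1cc(/C=C/I)cc(OCc2ccccc2)c1OC | intermediate
13 | (1R,2S)-2-phenylcyclohexanol | O[C@@H]1CCCC[C@H]1c1ccccc1 | starting material
14 | 1-(benzyloxy)-2,3-dimethoxy-5-[(E)-2-{[(1R,2S)-2-phenylcyclohexyl]oxy}vinyl]benzene | COc1cc(/C=C/O[C@@H]2CCCC[C@H]2c2ccccc2)cc(OCc2ccccc2)c1OC | intermediate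
15 | chloromagnesium 3,5-bis(benzyloxy)-2-{[(tert-butoxycarbonyl)oxy]methyl}-4-methoxyphenolate | CC(C)(C)OC(=O)OCc1c([O-])cc(OCc2ccccc2)c(OC)c1OCc1ccccc1.[Mg+]Cl | intermediate (not isolated)
16 | 3,5-bis(benzyloxy)-4-methoxy-6-methylidenecyclohexa-2,4-dien-1-one | C=C1C(=O)C=C(OCc2ccccc2)C(OC)=C1OCc1ccccc1 | intermediate (not isolated)
17 | (2S,3R)-5,7-bis(benzyloxy)-3-[3-(benzyloxy)-4,5-dimethoxyphenyl]-6-methoxy-2-{[(1R,2S)-2-phenylcyclohexyl]oxy}chroman | COc1cc([C@@H]2[C@@H](O[C@@H]3CCCC[C@H]3c3ccccc3)Oc3cc(OCc4ccccc4)c(OC)c(OCc4ccccc4)c3C2)cc(OCc2ccccc2)c1OC | intermediate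
18 | (3R)-5,7-bis(benzyloxy)-3-[3-(benzyloxy)-4,5-dimethoxyphenyl]-6-methoxychroman | COc1cc([C@@H]2COc3cc(OCc4ccccc4)c(OC)c(OCc4ccccc4)c3C2)cc(OCc2ccccc2)c1OC | intermediate
19 | (3R)-5,7-bis(benzyloxy)-3-[3-(benzyloxy)-4,5-dimethoxyphenyl]-6-methoxychroman-4-ol (C4 epimers) | COc1cc([C@@H]2COc3cc(OCc4ccccc4)c(OC)c(OCc4ccccc4)c3C2O)cc(OCc2ccccc2)c1OC | intermediate (not isolated)
20 | (3R)-5,7-bis(benzyloxy)-3-[3-(benzyloxy)-4,5-dimethoxyphenyl]-6-methoxychroman-4-one | COc1cc([C@@H]2COc3cc(OCc4ccccc4)c(OC)c(OCc4ccccc4)c3C2=O)cc(OCc2ccccc2)c1OC | intermediate
21 | (3R)-5,7-dihydroxy-3-(3-hydroxy-4,5-dimethoxyphenyl)-6-methoxychroman-4-one | COc1cc([C@@H]2COc3cc(O)c(OC)c(O)c3C2=O)cc(O)c1OC | target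

## Step count and least certain steps

Total: 14 steps. Longest linear sequence: 11 steps (steps 1–7 and 11–14, from 1).

**Step 11 (key step).** The most likely failure is that 16 condenses with itself faster than it is captured, because 14 is a 1,2-disubstituted enol ether whose nucleophilic carbon carries an aryl group. The second risk is insufficient facial discrimination, since the model depends on the conformation about the enol ether C–O bonds.
Fallback, from 14 and 9, returning at 18: the 2π partner is changed to a more nucleophilic enamine. Mild aqueous acid (oxalic acid, THF/H2O) hydrolyses 14 to 2-[3-(benzyloxy)-4,5-dimethoxyphenyl]acetaldehyde F1, with 13 recovered. Condensation with 2-(methoxymethyl)pyrrolidine (one enantiomer) over molecular sieves gives the (E)-enamine F2. Release of 16 from 9 with t-BuMgCl in the presence of F2 should give the trans 2-aminochroman F3. Dilute aqueous acid converts this to the lactol F4, and Et3SiH/BF3·OEt2 at −78 °C reduces F4 to 18. The amine enantiomer that furnishes 3R would be used.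

**Step 13.** The C4 cation can lose the C3 proton instead of being captured by water, or carbinol 19 can re-ionise under the acidity of the reduced quinone. Either process flattens C3 and destroys the stereocentre. The axial C3–H is well aligned for this elimination, so this is the weakest step after the key step.
Fallback, from 18, returning at 20: the elimination is taken on purpose and C3 is set again together with the C4 oxygen. DDQ in dry dioxane dehydrogenates 18 to the isoflavene F5 (the same compound as A6). Hydroboration with the enantiomer of monoisopinocampheylborane that delivers hydrogen to the required face of C3, followed by NaOH/H2O2, gives the trans carbinol F6. Dess–Martin periodinane buffered with NaHCO3 oxidises F6 to 20.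

**Step 12.** The oxocarbenium ion at C2 can lose the C3 proton reversibly, which would erode the configuration, or the endocyclic C2–O1 bond can ionise in place of the exocyclic one, which would open ring C.
Fallback, from 17, returning at 18: ring C is opened and closed again instead of being reduced in place. Dilute HCl in THF/H2O hydrolyses 17 to the lactol F4 (already defined above), with 13 recovered. NaBH4 in EtOH at 0 °C reduces the open hydroxy-aldehyde form to the phenol-diol F7. A Mitsunobu reaction (PPh3, diisopropyl azodicarboxylate, THF) between the phenol and the primary alcohol closes O1–C2 to give 18.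

**Step 10.** The hindered secondary alcohol may couple too slowly, so that base-induced loss of HI from 12 or decomposition of the vinyl iodide takes over.
Fallback, from 13 and 11, returning at 14: the enol ether is made by carbonyl olefination with stereospecific elimination. The sodium alkoxide of 13 (NaH, DMF) is alkylated with (diphenylphosphoryl)methyl 4-methylbenzenesulfonate to give the phosphine oxide F8. Lithiation with LiN(i-Pr)2 at −78 °C and addition to 11 (Horner–Wittig addition) gives β-hydroxy phosphine oxides, from which the pair F9 and F10 is separated by chromatography. Syn-elimination of diphenylphosphinate with KOt-Bu in THF converts both F9 and F10 to (E)-14.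

**Step 14.** Over-reduction of the benzylic ketone, slow cleavage of the hindered 5-O-benzyl ether, or partial racemisation on prolonged contact with the catalyst are possible.
Fallback, from 20, returning at 21: the benzyl groups are removed by Lewis-acid ionisation instead of hydrogenolysis, with BCl3 and pentamethylbenzene as cation scavenger in CH2Cl2 at −78 °C. This fallback makes no new compound (F0).

## Further compounds

F1 | step 11 | 2-[3-(benzyloxy)-4,5-dimethoxyphenyl]acetaldehyde | COc1cc(CC=O)cc(OCc2ccccc2)c1OC
F2 | step 11 | 1-{(E)-2-[3-(benzyloxy)-4,5-dimethoxyphenyl]vinyl}-2-(methoxymethyl)pyrrolidine (the SMILES of F2 and F3 omit the configuration of the pyrrolidine) | COCC1CCCN1/C=C/c1cc(OC)c(OC)c(OCc2ccccc2)c1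
F3 | step 11 | 1-{(2S,3R)-5,7-bis(benzyloxy)-3-[3-(benzyloxy)-4,5-dimethoxyphenyl]-6-methoxychroman-2-yl}-2-(methoxymethyl)pyrrolidine | COc1cc([C@@H]2[C@@H](N3CCCC3COC)Oc3cc(OCc4ccccc4)c(OC)c(OCc4ccccc4)c3C2)cc(OCc2ccccc2)c1OC
F4 | step 11 | (3R)-5,7-bis(benzyloxy)-3-[3-(benzyloxy)-4,5-dimethoxyphenyl]-6-methoxychroman-2-ol (C2 epimers) | COc1cc([C@@H]2C(O)Oc3cc(OCc4ccccc4)c(OC)c(OCc4ccccc4)c3C2)cc(OCc2ccccc2)c1OC
F5 | step 13 | 5,7-bis(benzyloxy)-3-[3-(benzyloxy)-4,5-dimethoxyphenyl]-6-methoxy-2H-chromene | COc1cc(C2=Cc3c(OCc4ccccc4)c(OC)c(OCc4ccccc4)cc3OC2)cc(OCc2ccccc2)c1OC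
F6 | step 13 | (3R,4S)-5,7-bis(benzyloxy)-3-[3-(benzyloxy)-4,5-dimethoxyphenyl]-6-methoxychroman-4-ol | COc1cc([C@@H]2COc3cc(OCc4ccccc4)c(OC)c(OCc4ccccc4)c3[C@H]2O)cc(OCc2ccccc2)c1OC
F7 | step 12 | 3,5-bis(benzyloxy)-2-{(2R)-2-[3-(benzyloxy)-4,5-dimethoxyphenyl]-3-hydroxypropyl}-4-methoxyphenol | COc1cc([C@H](CO)Cc2c(O)cc(OCc3ccccc3)c(OC)c2OCc2ccccc2)cc(OCc2ccccc2)c1OC
F8 | step 10 | diphenyl({[(1R,2S)-2-phenylcyclohexyl]oxy}methyl)phosphine oxide | O=P(CO[C@@H]1CCCC[C@H]1c1ccccc1)(c1ccccc1)c1ccccc1
F9 | step 10 | (1S,2R)-1-[3-(benzyloxy)-4,5-dimethoxyphenyl]-2-(diphenylphosphoryl)-2-{[(1R,2S)-2-phenylcyclohexyl]oxy}ethan-1-ol | O=P(c1ccccc1)(c1ccccc1)[C@@H](O[C@@H]1CCCC[C@H]1c1ccccc1)[C@@H](O)c1cc(OC)c(OC)c(OCc2ccccc2)c1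
F10 | step 10 | (1R,2S)-1-[3-(benzyloxy)-4,5-dimethoxyphenyl]-2-(diphenylphosphoryl)-2-{[(1R,2S)-2-phenylcyclohexyl]oxy}ethan-1-ol | O=P(c1ccccc1)(c1ccccc1)[C@H](O[C@@H]1CCCC[C@H]1c1ccccc1)[C@H](O)c1cc(OC)c(OC)c(OCc2ccccc2)c1
F0 | step 14 | none | none
A1 | alternative 1 | methyl 4-{5-[3-(benzyloxy)-4,5-dimethoxyphenyl]-4-oxo-4H-pyran-2-yl}-2-methoxy-3-oxobutanoate | COC(=O)C(OC)C(=O)Cc1cc(=O)c(-c2cc(OC)c(OC)c(OCc3ccccc3)c2)co1
A2 | alternative 1 | 3-[3-(benzyloxy)-4,5-dimethoxyphenyl]-5,7-dihydroxy-6-methoxy-4H-chromen-4-one | COc1cc(-c2coc3cc(O)c(OC)c(O)c3c2=O)cc(OCc2ccccc2)c1OC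
A3 | alternative 2 | 1-[4-(benzyloxy)-3,6-dimethoxy-2-(triisopropylsilyloxy)phenyl]-2-[3-(benzyloxy)-4,5-dimethoxyphenyl]-2-diazoethan-1-one | COc1cc(OCc2ccccc2)c(OC)c(O[Si](C(C)C)(C(C)C)C(C)C)c1C(=O)C(=[N+]=[N-])c1cc(OC)c(OC)c(OCc2ccccc2)c1
A4 | alternative 2 | (3R)-7-(benzyloxy)-3-[3-(benzyloxy)-4,5-dimethoxyphenyl]-6-methoxy-5-(triisopropylsilyloxy)chroman-4-one | COc1cc([C@@H]2COc3cc(OCc4ccccc4)c(OC)c(O[Si](C(C)C)(C(C)C)C(C)C)c3C2=O)cc(OCc2ccccc2)c1OC
A5 | alternative 3 | 2-[3-(benzyloxy)-4,5-dimethoxyphenyl]prop-2-enal | C=C(C=O)c1cc(OC)c(OC)c(OCc2ccccc2)c1
A6 | alternative 3 | 5,7-bis(benzyloxy)-3-[3-(benzyloxy)-4,5-dimethoxyphenyl]-6-methoxy-2H-chromene | COc1cc(C2=Cc3c(OCc4ccccc4)c(OC)c(OCc4ccccc4)cc3OC2)cc(OCc2ccccc2)c1OC
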